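Everything rests on cutting ring C at O1–C2 and at C4–C4a. This splits the flavanone into a 2-prenylphloroglucinol (ring A) and an epoxyprenylated cinnamoyl unit (C4–C3–C2 plus ring B) of similar size. The halves are first tied by a sacrificial O1–C4 ester (an aryl cinnamate). In one flask, light shifts the acyl carbon C4 from O1 to the ortho carbon C4a (photo-Fries), and a chiral cinchona thiourea then closes O1 onto C2 and sets 2S. The step exploits the local symmetry of ring A about its O1–C8a···C6 axis: both carbons ortho to O1 are equivalent, para C6 carries the prenyl group, and O5 and O7 are silylated, so only the 6-prenyl isomer can form.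

Key step: step 9

Assumption: the route is written for the member of the pseudoenantiomeric cinchona thiourea pair that delivers O1 to the Si face of C2 (2S).

Step 1
Reactants: 1 phloroglucinol; 2 prenyl bromide
Product: 3 2-prenylphloroglucinol
Conditions: KOH (1 equiv), H2O, 0 °C to rt; 1 in threefold excess
Reagents that add atoms: none
Why: C-prenylation (allylic SN2 alkylation) of the ambident phloroglucinolate in water, where hydrogen bonding to the oxygens directs attack to ring carbon and the excess of 1 limits polyalkylation.

Step 2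
Reactants: 3 2-prenylphloroglucinol
Product: 4 1,3,5-tris(tert-butyldimethylsilyloxy)-2-prenylbenzene
Conditions: TBSCl (3.6 equiv), imidazole, DMF, rt
Reagents that add atoms: tert-butyldimethylsilyl chloride, CC(C)(C)[Si](C)(C)Cl
Why: Imidazole-promoted O-silylation caps all three phenols and leaves the trisubstituted alkene untouched.

Step 3
Reactants: 4 1,3,5-tris(tert-butyldimethylsilyloxy)-2-prenylbenzene
Product: 5 3,5-bis(tert-butyldimethylsilyloxy)-4-prenylphenol
Conditions: n-Bu4NF (1.0 equiv), AcOH (1.0 equiv), THF, −20 °C
Reagents that add atoms: none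
Why: Sterically differentiated fluoride desilylation, in which the silyl ether para to the prenyl group is flanked only by ring hydrogens and is attacked at silicon faster than the two ethers crowded by the ortho prenyl CH2, while one buffered equivalent of fluoride stops the reaction at the monophenol.

Step 4
Reactants: 5 3,5-bis(tert-butyldimethylsilyloxy)-4-prenylphenol; 6 acryloyl chloride
Product: 7 3,5-bis(tert-butyldimethylsilyloxy)-4-prenylphenyl acrylate
Conditions: Et3N, CH2Cl2, −20 °C
Reagents that add atoms: none
Why: Base-mediated O-acylation of the only free phenol (the future O1) with an acid chloride, run cold to avoid conjugate addition to the acrylate.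

Step 5
Reactants: 8 4-bromophenol; 2 prenyl bromide
Product: 9 4-bromo-2-prenylphenol
Conditions: KOH (1 equiv), H2O, rt, vigorous stirring
Reagents that add atoms: none
Why: ortho-C-prenylation of a phenoxide in water, where solvation of the oxygen favours carbon alkylation, the para position is blocked by bromine and one equivalent of 2 limits the second ortho alkylation.

Step 6
Reactants: 9 4-bromo-2-prenylphenol
Product: 10 4-bromo-2-prenylphenyl tert-butyldimethylsilyl ether
Conditions: TBSCl, imidazole, DMF, rt
Reagents that add atoms: tert-butyldimethylsilyl chloride, CC(C)(C)[Si](C)(C)Cl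
Why: Standard O-silylation masks the phenol so that it cannot open the epoxide made in the next step.

Step 7
Reactants: 10 4-bromo-2-prenylphenyl tert-butyldimethylsilyl ether
Product: 11 (R)-epoxide of 10
Conditions: D-fructose-derived ketone catalyst (1,2:4,5-di-O-isopropylidene-β-D-erythro-2,3-hexodiulo-2,6-pyranose, 30 mol %), Oxone (2KHSO5·KHSO4·K2SO4), K2CO3, n-Bu4NHSO4, MeCN–CH2(OMe)2, aq. Na2B4O7/Na2EDTA buffer, 0 °C
Reagents that add atoms: potassium peroxymonosulfate, [K+].[O-]S(=O)(=O)OO
Why: Shi asymmetric epoxidation, in which the chiral dioxirane meets the trisubstituted alkene through the spiro transition state and transfers oxygen to the face that gives the R configuration at the epoxide CH, while the aryl bromide and the silyl ether are inert at 0 °C.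

Step 8
Reactants: 11 (R)-epoxide; 7 3,5-bis(tert-butyldimethylsilyloxy)-4-prenylphenyl acrylate
Product: 12 aryl (E)-cinnamate joining rings A and B through the O1–C4 ester
Conditions: Pd2(dba)3 (2 mol %), P(t-Bu)3 (8 mol %), Cy2NMe, dioxane, rt to 40 °C
Reagents that add atoms: none
Why: Mizoroki–Heck reaction, in which zerovalent palladium inserts into the C–Br bond, adds syn across the unhindered acrylate and eliminates syn to give the E-cinnamate, while the trisubstituted prenyl alkene, the epoxide, the aryl ester and the silyl ethers tolerate the mild amine base and low temperature.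

Step 9
Reactants: 12 aryl (E)-cinnamate
Product: 14 tris-O-TBS (2S)-6-prenylflavanone, via chalcone 13 (not isolated)
Conditions: (a) hν (300 nm), degassed toluene (3 mM), FEP flow coil, 20 °C; (b) lamp off, no work-up, concentrate to 0.1 M, N-[3,5-bis(trifluoromethyl)phenyl]thiourea of 9-amino-9-deoxy-epi-quinine or 9-amino-9-deoxy-epi-quinidine (15 mol %, the pseudoenantiomer that delivers 2S), −20 °C
Reagents that add atoms: none
Why: Excitation of aryl ester 12 cleaves the O1–C4 acyl bond homolytically, and the solvent-caged aryloxyl/cinnamoyl radical pair recombines at a carbon ortho to O1 (C4–C4a formed) and tautomerises to the hydrogen-bonded E-2'-hydroxychalcone 13, which survives further irradiation because excited-state proton transfer deactivates it. With the lamp off, the thiourea unit of the catalyst binds the C4 carbonyl while its quinuclidine nitrogen takes the O1 proton, O1 adds to C2 of the enone (O1–C2 formed) and the enolate is protonated at C3. The closest known reaction types are the photo-Fries rearrangement of phloroglucinol-type aryl cinnamates to 2'-hydroxychalcones, the one-pot photo-Fries/oxa-Michael route from aryl enoates to chroman-4-ones and the cinchona thiourea-catalysed asymmetric cyclisation of 2'-hydroxychalcones to flavanones. Ring C closes in the 6-endo-trig mode. The new stereocentre C2 is controlled by the catalyst, which leaves only the Si face of C2 open to O1 and so gives 2S, while the remote epoxide carbon is untouched and turns the minor C2 epimer into a separable diastereomer. The regioselectivity needed (6-prenyl, not 8-prenyl, and no para shift) is secured by the substrate, since the two carbons ortho to O1 are equivalent, the para carbon C6 carries the prenyl group and O5 and O7 are silylated so that only O1 can close the ring.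

Step 10
Reactants: 14 tris-O-TBS (2S)-6-prenylflavanone
Product: 15 target flavanone
Conditions: n-Bu4NF (3.3 equiv), AcOH (3.5 equiv), THF, 0 °C; pH 7 phosphate work-up
Reagents that add atoms: none
Why: Fluoride-mediated cleavage of the three aryl silyl ethers, buffered with acetic acid so that the phenols stay protonated and neither retro-oxa-Michael opening at C2 nor attack of O4' on the neighbouring epoxide is triggered.

Compound list
1 | phloroglucinol (benzene-1,3,5-triol) | Oc1cc(O)cc(O)c1 | starting material
2 | prenyl bromide (1-bromo-3-methylbut-2-ene) | CC(C)=CCBr | starting material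
3 | 2-prenylphloroglucinol [2-(3-methylbut-2-enyl)benzene-1,3,5-triol] | CC(C)=CCc1c(O)cc(O)cc1O | intermediate
4 | 1,3,5-tris(tert-butyldimethylsilyloxy)-2-(3-methylbut-2-enyl)benzene | CC(C)=CCc1c(O[Si](C)(C)C(C)(C)C)cc(O[Si](C)(C)C(C)(C)C)cc1O[Si](C)(C)C(C)(C)C | intermediate
5 | 3,5-bis(tert-butyldimethylsilyloxy)-4-(3-methylbut-2-enyl)phenol | CC(C)=CCc1c(O[Si](C)(C)C(C)(C)C)cc(O)cc1O[Si](C)(C)C(C)(C)C | intermediate
6 | acryloyl chloride | C=CC(=O)Cl | starting material
7 | 3,5-bis(tert-butyldimethylsilyloxy)-4-(3-methylbut-2-enyl)phenyl acrylate | C=CC(=O)Oc1cc(O[Si](C)(C)C(C)(C)C)c(CC=C(C)C)c(O[Si](C)(C)C(C)(C)C)c1 | intermediate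
8 | 4-bromophenol | Oc1ccc(Br)cc1 | starting material
9 | 4-bromo-2-(3-methylbut-2-enyl)phenol | CC(C)=CCc1cc(Br)ccc1O | intermediate
10 | [4-bromo-2-(3-methylbut-2-enyl)phenoxy](tert-butyl)dimethylsilane | CC(C)=CCc1cc(Br)ccc1O[Si](C)(C)C(C)(C)C | intermediate
11 | [4-bromo-2-{[(2R)-3,3-dimethyloxiran-2-yl]methyl}phenoxy](tert-butyl)dimethylsilane | CC(C)(C)[Si](C)(C)Oc1ccc(Br)cc1C[C@H]2OC2(C)C | intermediate
12 | 3,5-bis(tert-butyldimethylsilyloxy)-4-(3-methylbut-2-enyl)phenyl (E)-3-[4-(tert-butyldimethylsilyloxy)-3-{[(2R)-3,3-dimethyloxiran-2-yl]methyl}phenyl]acrylate | CC(C)=CCc1c(O[Si](C)(C)C(C)(C)C)cc(OC(=O)/C=C/c2ccc(O[Si](C)(C)C(C)(C)C)c(C[C@H]3OC3(C)C)c2)cc1O[Si](C)(C)C(C)(C)C | intermediate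
13 | (E)-1-[6-hydroxy-2,4-bis(tert-butyldimethylsilyloxy)-3-(3-methylbut-2-enyl)phenyl]-3-[4-(tert-butyldimethylsilyloxy)-3-{[(2R)-3,3-dimethyloxiran-2-yl]methyl}phenyl]prop-2-en-1-one | CC(C)=CCc1c(O[Si](C)(C)C(C)(C)C)cc(O)c(C(=O)/C=C/c2ccc(O[Si](C)(C)C(C)(C)C)c(C[C@H]3OC3(C)C)c2)c1O[Si](C)(C)C(C)(C)C | intermediate
14 | (2S)-5,7-bis(tert-butyldimethylsilyloxy)-2-[4-(tert-butyldimethylsilyloxy)-3-{[(2R)-3,3-dimethyloxiran-2-yl]methyl}phenyl]-6-(3-methylbut-2-enyl)chroman-4-one | CC(C)=CCc1c(O[Si](C)(C)C(C)(C)C)cc2c(c1O[Si](C)(C)C(C)(C)C)C(=O)C[C@@H](c1ccc(O[Si](C)(C)C(C)(C)C)c(C[C@H]3OC3(C)C)c1)O2 | intermediate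
15 | (2S)-5,7-dihydroxy-2-[4-hydroxy-3-{[(2R)-3,3-dimethyloxiran-2-yl]methyl}phenyl]-6-(3-methylbut-2-enyl)chroman-4-one | CC(C)=CCc1c(O)cc2c(c1O)C(=O)C[C@@H](c1ccc(O)c(C[C@H]3OC3(C)C)c1)O2 | target

Total step count: 10. Longest linear sequence: 7 steps (1, 2, 3, 4, 8, 9, 10).

Steps most likely to fail

Step 9. The acyl shift may stall in three ways: the radical pair escapes from the solvent cage, E/Z isomerisation of the cinnamate drains the excitation energy, and the growing chalcone absorbs the light. The fallback replaces the photochemical shift with a polar, stepwise acylation and sets out from 5 and 11.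
- Iodination of 5 ortho to the free hydroxyl group (N-iodosuccinimide, CH2Cl2, −20 °C) would give 2-iodo-3,5-bis(tert-butyldimethylsilyloxy)-4-prenylphenol F1.
- Mizoroki–Heck coupling of 11 with N-methoxy-N-methylacrylamide under the conditions of step 8 would give the N-methoxy-N-methyl cinnamamide F2.
- F1 with i-PrMgCl·LiCl (2.1 equiv, THF, −20 °C; deprotonation, then iodine–magnesium exchange) would give the O,C-dimagnesiated arene F3.
- Addition of F3 to F2 and a buffered NH4Cl quench would release chalcone 13.

The route is rejoined at 13, which is then purified and cyclised with the thiourea as in stage b of step 9.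

Step 10. The liberated O4' phenoxide may open the neighbouring epoxide by 5-exo closure. Basic fluoride may also open ring C by a retro-oxa-Michael reaction, with loss of the C2 configuration. The fallback is a trap-and-release sequence that sets out from 14. Fluoride cleavage in the presence of acetic anhydride (n-Bu4NF, Ac2O, THF, −20 °C) would acetylate each phenoxide as it is freed and give the flavanone triacetate F4. Lipase-catalysed alcoholysis (Candida antarctica lipase B, n-BuOH, t-BuOMe, 30 °C) would then free the three phenols at neutral pH and arrive at 15.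

Step 3. Discrimination between the three silyl ethers may be insufficient, and desilylation may run on to diols. The fallback moves the selectivity to a bond-forming event with a bulky acyl group and sets out from 3. Pivaloyl chloride (1.0 equiv, Et3N, CH2Cl2, −78 °C) would acylate the least hindered hydroxyl group and give 3,5-dihydroxy-4-prenylphenyl pivalate F5. TBSCl and imidazole would give 3,5-bis(tert-butyldimethylsilyloxy)-4-prenylphenyl pivalate F6. Reductive removal of the ester (i-Bu2AlH, CH2Cl2, −78 °C), which spares the aryl silyl ethers, would come back to the route at 5.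

Further compounds
F1 | step 9 | 2-iodo-3,5-bis(tert-butyldimethylsilyloxy)-4-(3-methylbut-2-enyl)phenol | CC(C)=CCc1c(O[Si](C)(C)C(C)(C)C)cc(O)c(I)c1O[Si](C)(C)C(C)(C)C
F2 | step 9 | (E)-3-[4-(tert-butyldimethylsilyloxy)-3-{[(2R)-3,3-dimethyloxiran-2-yl]methyl}phenyl]-N-methoxy-N-methylacrylamide | CON(C)C(=O)/C=C/c1ccc(O[Si](C)(C)C(C)(C)C)c(C[C@H]2OC2(C)C)c1
F3 | step 9 | O,C-dimagnesiated arene from F1 (chloromagnesium phenoxide bearing an ortho arylmagnesium chloride) | CC(C)=CCc1c(O[Si](C)(C)C(C)(C)C)cc(O[Mg]Cl)c([Mg]Cl)c1O[Si](C)(C)C(C)(C)C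
F4 | step 10 | (2S)-5,7-diacetoxy-2-[4-acetoxy-3-{[(2R)-3,3-dimethyloxiran-2-yl]methyl}phenyl]-6-(3-methylbut-2-enyl)chroman-4-one | CC(C)=CCc1c(OC(C)=O)cc2c(c1OC(C)=O)C(=O)C[C@@H](c1ccc(OC(C)=O)c(C[C@H]3OC3(C)C)c1)O2
F5 | step 3 | 3,5-dihydroxy-4-(3-methylbut-2-enyl)phenyl pivalate | CC(C)=CCc1c(O)cc(OC(=O)C(C)(C)C)cc1O
F6 | step 3 | 3,5-bis(tert-butyldimethylsilyloxy)-4-(3-methylbut-2-enyl)phenyl pivalate | CC(C)=CCc1c(O[Si](C)(C)C(C)(C)C)cc(OC(=O)C(C)(C)C)cc1O[Si](C)(C)C(C)(C)C
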